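**Retrosynthetic overview**
1. C16 is set last, by exo-face hydrogenation of a 16-methylene-15-ketone. That enone comes from α-methylenation of a bicyclo[3.2.1]octenone.
2. Ring D (C13–C16) comes from Pd(II) oxidative cycloalkenylation of a C8-acetyl enol silane onto a Δ12 cyclohexene.
3. Key step: ring C, quaternary C8 and C9 come from an intermolecular Diels–Alder reaction of butadiene with an α-acetyl-α,β-unsaturated spiro-δ-lactone. The acetyl activator later becomes C15/C16. Kaurane ring B is never built, so the route uses no C6–C7 cleavage, no tethered IMDA and no vinyl-radical D-ring closure.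
4. The spiro-lactone and C10 come from Ti(III) epoxide opening, Giese addition to an acrylate, and lactonisation.
5. C4, C5 and C6 come from Cu-catalysed asymmetric conjugate alkenylation of 3-methylcyclohexenone, enolate trapping, a C6 acetal and thermodynamic acetalisation. Ring order: A → THF acetal → lactone → C → D.

Assumption: ent-kaurane numbering is used. The SMILES is read as 4R,5R,6S,8S,9S,10R,13R,16R, with 6-OMe anti to C10, C19/C6/C20 on one face of ring A, and the 16-methyl endo (syn to the C11–C12 bridge).

**Step 1**
Reactants: 1 3-methylcyclohex-2-en-1-one; 2 hex-1-yne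
Product: 3 silyl enol ether of 3-[(E)-hex-1-enyl]-3-methylcyclohexanone, with the enol double bond toward the quaternary carbon
Conditions: 2, DIBAL-H, heptane, 55 °C; then 1, CuTC (5 mol %), chiral SimplePhos-type phosphinamine ligand (enantiomer chosen for the configuration drawn), Et2O, −30 °C; then TMSOTf, THF, 0 °C
Reagents that add atoms: TMSOTf, C[Si](C)(C)OS(=O)(=O)C(F)(F)F
Why: Tandem hydroalumination and Cu-catalysed asymmetric conjugate addition of an alkenylalane to a β-substituted cyclic enone sets quaternary C4 under ligand control (typically ≥90 % ee; the alkenyl group is a masked C19), and silylation of the regiodefined aluminium enolate fixes the Δ5(10) enol ether, which deprotonation of the ketone cannot give.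

**Step 2**
Reactants: 3
Product: 4 2-(dimethoxymethyl)-3-[(E)-hex-1-enyl]-3-methylcyclohexanone (C5 epimers)
Conditions: HC(OMe)3, BF3·OEt2, CH2Cl2, −78 °C
Reagents that add atoms: trimethyl orthoformate, COC(OC)OC
Why: Mukaiyama-type alkylation of the enol silane by the small dimethoxycarbenium ion installs C6 at the aldehyde oxidation level even at the neopentyl C5, and the C5 configuration does not matter here because it is still epimerisable and is corrected in step 4.

**Step 3**
Reactants: 4
Product: 5 2-(dimethoxymethyl)-1-methyl-3-oxocyclohexane-1-carbaldehyde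
Conditions: O3, CH2Cl2, −78 °C; then PPh3, −78 °C → rt
Reagents that add atoms: ozone, [O-][O+]=O
Why: Criegee ozonolysis of the only C=C bond unmasks the C19 aldehyde (pentanal is lost) without touching the ketone, the acetal or non-epimerisable C4.

**Step 4**
Reactants: 5
Product: 6 cis-fused keto acetal, (3S,3aS,7aR)-3-methoxy-7a-methylhexahydro-2-benzofuran-4(1H)-one
Conditions: NaBH4, CH2Cl2–MeOH (7:3), −78 °C; then CSA, MeOH, 40 °C
Reagents that add atoms: none (hydride only; one MeOH is lost; exchange with solvent MeOH is degenerate)
Why: Low-temperature borohydride reduces the aldehyde chemoselectively over the hindered ketone and acid-catalysed transacetalisation closes the THF ring, and because C5 (α to C=O) and C6 (acetal) both equilibrate, the mixture converges on the most stable isomer, which is cis-fused (as for angular-methyl hydrindanones) with OMe on the convex face anti to C10, so C5 and C6 are set from C4.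

**Step 5**
Reactants: 6
Product: 7 (3S,3aS,7aR)-3-methoxy-7a-methyl-4-methylideneoctahydro-2-benzofuran
Conditions: Cp2TiMe2, toluene, 75 °C, dark
Reagents that add atoms: Petasis reagent, [CH3-].[CH3-].[Ti+4].c1cc[cH-]c1.c1cc[cH-]c1
Why: Petasis methylenation is non-basic and tolerates acetals, so the hindered, enolisable β-keto acetal is olefinated without C5 epimerisation or E1cB loss of alkoxide.

**Step 6**
Reactants: 7
Product: 8 C10–C20 spiro-epoxide of 7 (major isomer has O on the convex face)
Conditions: mCPBA, NaHCO3, CH2Cl2, 0 °C
Reagents that add atoms: mCPBA, OOC(=O)c1cccc(Cl)c1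
Why: Buffered Prilezhaev epoxidation of the only alkene is straightforward, and the new C10 configuration is irrelevant because C10 becomes a planar radical in step 7.

**Step 7**
Reactants: 8; 9 2,2,2-trifluoroethyl acrylate
Product: 10 spiro-δ-lactone (C20H2–O syn to C6/C19; C9H2 anti; 4R,5R,6S,10R)
Conditions: Cp2TiCl2, Zn, 2,4,6-collidine·HCl, 9 (5 equiv), THF, rt
Reagents that add atoms: none (both partners are numbered; H at C8 comes from collidinium; CF3CH2OH is lost)
Why: Ti(III) reductive epoxide opening (Nugent–RajanBabu/Gansäuer) gives the tertiary C10 radical, Giese addition to the acrylate takes place on the convex face (anti to vicinal C6 and to the 1,3-axial C19H2O), and the Ti alkoxide closes onto the activated ester, so quaternary C10 and the lactone form in one operation.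

**Step 8**
Reactants: 10
Product: 11 8-acetyl spiro-lactone (C8 epimers/enol)
Conditions: LDA (2.2 equiv), THF, −78 °C; then 1-acetylimidazole, −78 → −20 °C
Reagents that add atoms: 1-acetylimidazole, CC(=O)n1ccnc1
Why: Crossed Claisen C-acylation of the lactone enolate introduces C15/C16 (the second equivalent of base absorbs the acidic product), and the C8 configuration is erased in step 9.

**Step 9**
Reactants: 11
Product: 12 8-acetyl-Δ8(9) spiro-lactone (3-acetyl-5,6-dihydropyran-2-one)
Conditions: PhSeCl, pyridine, CH2Cl2, 0 °C; then 30 % H2O2, 0 °C; used directly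
Reagents that add atoms: none (Se enters and leaves; net loss of 2 H)
Why: α-Selenenylation of the β-dicarbonyl followed by selenoxide syn-elimination can only proceed toward C9, the sole carbon bearing β-hydrogens, and the product cannot tautomerise because C10 is quaternary.

**Step 10 (key step)**
Reactants: 12; 13 buta-1,3-diene
Product: 14 cis-fused Δ12-cyclohexene/δ-lactone bearing the acetyl group on quaternary C8 (8S,9S)
Conditions: 13 (excess), ZnCl2 (1 equiv), CH2Cl2–Et2O, −20 °C → rt, sealed tube
Reagents that add atoms: none
Why: This is a normal-demand Diels–Alder reaction of a chelated 2-acyl enoate (the reactivity known for 2-carboalkoxy-4,4-dialkylcyclohexenones), in which suprafacial addition forces C7 and C10 cis, butadiene adds to the face syn to C1H2 because the other face is covered by C5 and its gauche C6 acetal carbon, C8 and C9 are therefore set from C10 in one step, and a symmetrical diene removes regiochemical and endo/exo issues.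

**Step 11**
Reactants: 14
Product: 15 TBS enol ether of the acetyl group (C15(OTBS)=C16H2)
Conditions: KHMDS, THF, −78 °C; then TBSCl
Reagents that add atoms: TBSCl, CC(C)(C)[Si](C)(C)Cl
Why: Kinetic enolate O-silylation is unambiguous because the acetyl CH3 is the only enolisable position (C8 is quaternary), and no Lewis acid is present that could harm the acetal.

**Step 12**
Reactants: 15
Product: 16 bicyclo[3.2.1]oct-ene ketone (C15=O, C16H2, Δ11; 13R)
Conditions: Pd(OAc)2 (20 mol %), O2 (1 atm), DMSO, 45 °C
Reagents that add atoms: none
Why: In this Pd(II) oxidative cycloalkenylation of a silyl enol ether (Saegusa/Kende–Toyota type) the Pd enolate has no β-hydrogen for dehydrogenation, so it undergoes 5-exo syn-insertion into Δ12 and β-H elimination toward C11, and the one-atom C14 tether allows bonding only on the ring C face carrying C15, which sets C13.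

**Step 13**
Reactants: 16
Product: 17 16-methylene-15-ketone (Δ11 retained)
Conditions: LiHMDS, THF, −78 °C; CH2=NMe2+ I−, → rt; then MeI, CH2Cl2; then DBU
Reagents that add atoms: Eschenmoser's salt, C=[N+](C)C.[I-]
Why: Regiospecific enolisation at C16 (the only α-CH2), Mannich reaction, quaternisation and E1cB elimination make up the standard α-methylenation of 15-oxo-kauranoids, and the non-nucleophilic bases avoid retro-Claisen cleavage of the non-enolisable β-keto lactone.

**Step 14**
Reactants: 17
Product: 18 ludongnin I
Conditions: H2 (1 atm), 10 % Pd/C, EtOAc, rt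
Reagents that add atoms: none
Why: Heterogeneous syn-hydrogenation saturates Δ11 (no new stereocentre) and adds to the exocyclic enone from the exo face of the bicyclo[3.2.1]octane (syn to C14, because the endo face is shielded by the C9–C11–C12 bridge), which places H-16 exo and the methyl endo (16R), and neutral conditions keep this kinetically set centre from epimerising.

**Compound list**
1 | 3-methylcyclohex-2-en-1-one | CC1=CC(=O)CCC1 | starting material
2 | hex-1-yne | CCCCC#C | starting material
3 | {[(3S)-3-[(1E)-hex-1-enyl]-3-methylcyclohex-1-en-1-yl]oxy}trimethylsilane | CCCC/C=C/[C@]1(C)CCCC(O[Si](C)(C)C)=C1 | intermediate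
4 | (3S)-2-(dimethoxymethyl)-3-[(1E)-hex-1-enyl]-3-methylcyclohexan-1-one (C2 epimers) | CCCC/C=C/[C@]1(C)CCCC(=O)C1C(OC)OC | intermediate
5 | (1R)-2-(dimethoxymethyl)-1-methyl-3-oxocyclohexane-1-carbaldehyde (C2 epimers) | O=C[C@]1(C)CCCC(=O)C1C(OC)OC | intermediate
6 | (3S,3aS,7aR)-3-methoxy-7a-methylhexahydro-2-benzofuran-4(1H)-one | CO[C@H]1OC[C@]2(C)CCCC(=O)[C@H]12 | intermediate
7 | (3S,3aS,7aR)-3-methoxy-7a-methyl-4-methylideneoctahydro-2-benzofuran | CO[C@H]1OC[C@]2(C)CCCC(=C)[C@H]12 | intermediate
8 | C10–C20 spiro-epoxide of 7 (major isomer drawn; dr inconsequential) | CO[C@H]1OC[C@]2(C)CCC[C@]3(CO3)[C@H]12 | intermediate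
9 | 2,2,2-trifluoroethyl prop-2-enoate | C=CC(=O)OCC(F)(F)F | starting material
10 | spiro-δ-lactone (4R,5R,6S,10R) | CO[C@H]1OC[C@]2(C)CCC[C@]3(COC(=O)CC3)[C@H]12 | intermediate
11 | 8-acetyl spiro-δ-lactone (C8 unfixed) | CO[C@H]1OC[C@]2(C)CCC[C@]3(COC(=O)C(C(C)=O)C3)[C@H]12 | intermediate
12 | 8-acetyl-Δ8(9) spiro-δ-lactone | CO[C@H]1OC[C@]2(C)CCC[C@]3(COC(=O)C(C(C)=O)=C3)[C@H]12 | intermediate
13 | buta-1,3-diene | C=CC=C | starting material
14 | Diels–Alder adduct, 8-acetyl-Δ12, cis-fused (4R,5R,6S,8S,9S,10R) | CO[C@H]1OC[C@]2(C)CCC[C@]3(COC(=O)[C@]4(CC=CC[C@H]43)C(C)=O)[C@H]12 | intermediate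
15 | TBS enol ether of 14 | CO[C@H]1OC[C@]2(C)CCC[C@]3(COC(=O)[C@]4(CC=CC[C@H]43)C(=C)O[Si](C)(C)C(C)(C)C)[C@H]12 | intermediate
16 | 17-nor-Δ11-15-ketone, bicyclo[3.2.1]octene (…8S,9S,10R,13R) | CO[C@H]1OC[C@]2(C)CCC[C@]3(COC(=O)[C@@]45C[C@@H](C=C[C@H]43)CC5=O)[C@H]12 | intermediate
17 | Δ11,Δ16(17)-15-ketone (13S by CIP; same spatial arrangement as 16) | CO[C@H]1OC[C@]2(C)CCC[C@]3(COC(=O)[C@@]45C[C@@H](C=C[C@H]43)C(=C)C5=O)[C@H]12 | intermediate
18 | ludongnin I (4R,5R,6S,8S,9S,10R,13R,16R) | CO[C@H]1OC[C@]2(C)CCC[C@]3(COC(=O)[C@@]45C[C@@H](CC[C@H]43)[C@@H](C)C5=O)[C@H]12 | target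

**Totals**
Total steps: 14. Longest linear sequence: 14, from 3-methylcyclohexenone. No protecting groups are used.

**Steps most likely to fail**
1. **Step 10.** The β-carbon sits next to the spiro quaternary centre, the acetal must survive ZnCl2, and the face selectivity is predicted rather than proven.
   Fallback: use the polarity-matched 2-(TBSO)buta-1,3-diene, whose CH2 terminus bonds to C9. The resulting C12 enol silane is then joined to C16 by intramolecular oxidative enolate coupling (CAN or Cu(II)). The less hindered C12 ketone is removed through its tosylhydrazone (Caglioti reduction).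
2. **Step 12.** Insertion into an internal cis-alkene may be slow, and Pd–H migration toward C9 is possible.
   Fallback: close ring D by a radical route. NBS converts 15 into the bromomethyl ketone, and (TMS)3SiH/AIBN then drives a 5-exo α-keto radical cyclisation onto C13. This gives 11,12-dihydro-16 directly, and steps 13–14 are unchanged.
3. **Step 7.** The tertiary radical may disproportionate to an allylic alcohol or add with low diastereoselectivity.
   Fallback: build C10 by a polar route. Hydroboration–oxidation of 7 and then oxidation give the C20 aldehyde. Enamine or enolate Michael addition to methyl acrylate follows, with the electrophile entering from the convex face so that CHO remains syn to C6. NaBH4 reduction with spontaneous lactonisation then gives 10.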